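The protic impurity cannot quench more starting material than it has partners for, one for one, and with 0.0400 M of it against 0.20 M of starting material, that loss is capped at 20.0% of the charge.

    starting material + enzyme → target + enzyme, rate k1*[starting material]*[enzyme]/(1 + ([starting material]/Km1) + ([starting material]/Ksi1)^2) (Km1 = 14 mM, Ksi1 = 33 mM, k1 = 2900 M⁻¹ min⁻¹)
    starting material + protic impurity → quenched substrate (k2 = 0.052 M⁻¹ min⁻¹)
    target ⇌ isomer of the product (K3 = 3.1, k3 = 0.0011 min⁻¹)

all flasks: protic impurity 0.0400 M; enzyme 20 µM

| flask | starting material | time | remark |
|---|---|---|---|
| alpha | 0.20 M | 8.0 d | everything together in a closed stirred flask, run for 8.0 d |
| eta | 0.20 M |  | a single well-mixed tank run continuously and read at steady state, 8.0 d in it on average |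
| gamma | 0.20 M (fed, over 4.00 d) | 8.0 d | a stirred flask in which starting material is dosed at a steady rate over 4.00 d without added volume, worked up at 8.0 d |
| delta | 0.20 M |  | a single well-mixed tank run continuously and read at steady state, 40.0 d in it on average |

- the stated concentrations are those of everything mixed, before any reaction; amounts are the same in each set-up
- the feed brings no volume worth counting
- run time (alpha): 8.0 d

- the set-up with the highest amount of target at the outlet or at the end, in percent of the starting material put in ("none" if the first two lie within 2 percentage points) (alpha / eta / gamma / delta / none)
- amount of target at the outlet or at the end, in percent of the starting material put in, alpha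
- amount of target at the outlet or at the end, in percent of the starting material put in, eta
- amount of target at the outlet or at the end, in percent of the starting material put in, gamma
- amount of target at the outlet or at the end, in percent of the starting material put in, delta

We count in fractions of the charge, with x the starting material still unreacted, so that Km1 becomes 0.0700 and Ksi1 becomes 0.165. We begin with the enzyme step by itself, which turns starting material into target and has no competitor.

Now we add the quench. Dividing the enzyme's rate by the quench's removes time and leaves the branching ratio, a selectivity factor: starting material sent to product per unit quenched at that instant. With the impurity at its charge, its value as x approaches zero is 27.9, and at any x we divide this by one plus x over 0.0700 plus the square of x over 0.165. At the start of alpha, where x is one, the ratio is 0.536, so the quench runs faster than the enzyme and takes 65.1% of what reacts at that moment. Taking the starting material of alpha as fully reacted, the cap leaves 80.0% or more of the charge as product. In eta, inflow against consumption, with the enzyme taken as uninhibited and the impurity at its charge, gives x of 0.00144, so we reckon the ratio at 27.3 and the share of what reacts that becomes product at 96.5%.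

Last we add the isomerisation. Its forward half-life of 0.438 d is shorter than 8.0 d, so we take the closed flasks to equilibrium, with target at 24.4% of product. That puts our figure for alpha at 19.5% or more. In a tank, outflow competes with isomerisation, and the balance holds target at 28.6% of product in eta and 25.3% in delta. Taking the product share of eta for delta as well, we reckon 27.6% for eta and 24.4% for delta.

The forecast names eta, with 20% for alpha, 27.7% for eta, 23.6% for gamma and 24.5% for delta, on the ground that in the eta tank “its continuous washout keeps target above that equilibrium share”. Our own figures for the two tanks were 27.6% and 24.4%, so they are not quite its values.

The simulation gives 19.9% for alpha, 27.7% for eta, 23.6% for gamma and 24.5% for delta, so eta leads. In gamma the highest concentration of starting material stood at 6.06 × 10⁻⁴ M, where the branching ratio, with the impurity at its charge, is 26.7, which sends 96.4% of what reacts at that moment to product.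

Its constants were drawn at random within sensible limits; the rest is arithmetic.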